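(All runs are calculated with constants of no real substance; noise was put on by code.)

The amounts come first: each exchange takes one incoming ligand from a supply that the protic impurity also draws on.

| setting | north-east | flask |
|---|---|---|
| starting complex | 8.5 mM | 17 mM |
| incoming ligand | 17 mM | 17.0 mM |
| leaving ligand | 8.5 mM | 8.50 mM |
| protic impurity | 5.1 mM | 5.10 mM |
| remark | run made earlier |  |
| time |  | 6.0 h |

north-east run (percent of the starting complex charged)

| time / min | complex with one exchanged / % | starting complex / % |
|---|---|---|
| 3.00 | 1.4 | 99.3 |
| 6.00 | 3.4 | 96.9 |
| 15.0 | 5.0 | 94.5 |
| 40.0 | 12.4 | 87.1 |

(scatter of a reading: 1 percentage point)

- candidate steps: leaving ligand -> by-product carried off; starting complex + incoming ligand <-> leaving ligand + complex with one exchanged; protic impurity + incoming ligand -> quenched reagent; complex with one exchanged + incoming ligand <-> leaving ligand + complex with two exchanged; complex with two exchanged + incoming ligand <-> leaving ligand + complex with three exchanged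

1. equivalents of incoming ligand to starting complex, everything else as given, that leave most complex with one exchanged at 6.0 h
2. the amount of complex with one exchanged then, in percent of the starting complex charged
3. the amount of complex with one exchanged with the amounts as given

What do the north-east readings give? Starting complex stands at 87.1 % after 40.0 min, a first-order fall of 0.207 h⁻¹ as read, and the complex with one exchanged holds nearly all of the loss.

Does that rate carry over to the flask? At the start, yes, since c(incoming ligand) is the same in both. But the flask charges twice the starting complex, so its ligand thins faster than in the north-east run.

How do you count that? Take the impurity as a correction to the ligand charge, 30.0 % of it. The ligand budget is c(incoming ligand) minus c(protic impurity), divided by c(starting complex): the equivalents per starting complex left once the impurity has taken its whole charge. My reckoning gives 0.700 for the flask and 1.40 for the north-east run.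

And the weak spot? The readings do not show how fast the impurity takes its share, so the budget is a count and not a clock. Still, it stands below one equivalent, so I take incoming ligand as the limiting reagent in the flask. The budget is my estimate of the uptake that ligand can pay for, not a bound, since the impurity need not take its whole charge.

The forecast says 36 % as charged and 42 % at 1.5 equiv, on the ground that the flask “depletes the ligand substantially”.

The simulation gives 35.2 % as charged and 42.0 % at 1.85 equiv, which is 1.23 times the forecast's equivalents.

    leaving ligand → by-product carried off (k = 0.680 h⁻¹)
    starting complex + incoming ligand ⇌ leaving ligand + complex with one exchanged (K = 0.830, k = 13.0 M⁻¹ h⁻¹)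
    protic impurity + incoming ligand → quenched reagent (k = 25.0 M⁻¹ h⁻¹)
    complex with one exchanged + incoming ligand ⇌ leaving ligand + complex with two exchanged (K = 1.60, k = 7.50 M⁻¹ h⁻¹)
    complex with two exchanged + incoming ligand ⇌ leaving ligand + complex with three exchanged (K = 1.40, k = 3.10 M⁻¹ h⁻¹)

By the asked time the flask has taken up 0.521 equiv of its budget of 0.700. The largest single effect on the amount of complex with one exchanged as charged comes from the carrying off of leaving ligand : the run without that step gives 24.3 % against 35.2 %, a difference of 11 percentage points. At the best charge the budget is 1.55.

In the neighbour with 6.8 mM of starting complex, the budget is 1.75, above that best value, so I expect an amount near the best. The computed result is 41.4 %.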